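**Plan**

1. Retrosynthetic cuts, in order: the four O–Si bonds; C2–C3 of ring C (1,3 O-to-C shift); the exocyclic C4=CH2 (back to a lactone C=O); C6–alkenyl (Suzuki); C8–prenyl (Claisen shift from O7); the two acetal C–O bonds at C2 that join the ring-A acid to the ring-B aldehyde.
2. Enabling feature: ring C is a 4-pyranone fused to ring A, with O1 and C4 on the adjacent carbons C8a and C4a. Its O1–C2(aryl)–C3–C4(=O) unit is the rearranged form of the O1–C2H(aryl)–O3–C4(=CH2) unit of a 2-aryl-4-methylene-1,3-benzodioxine, which a salicylic-type acid and an aldehyde provide.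
3. Forward: rings A and B are first joined as a racemic benzodioxinone. Ring A is then fully substituted on this acylal (O7 ether, C6 iodide, Claisen shift to C8, coupling at C6). The lactone is methylenated and ring C is closed in the penultimate step.
4. Stereochemistry: C2 (S) is the only stereocentre. It is set by the counter-anion of a chiral acid in the enantioconvergent ring-C closure, after all basic and thermal steps, and only a buffered desilylation follows. The E-alkene comes from syn-hydroboration and a stereoretentive coupling.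

Key step: step 11

Remark: the sense of induction of the chiral acid cannot be predicted for this new reaction; the enantiomer of the catalyst that screening shows to favour (2S) is used.

**Step 1**
Reactants: 1 2,4-dihydroxybenzaldehyde
Product: 2 2,4-bis(triisopropylsilyloxy)benzaldehyde
Conditions: TIPSOTf, 2,6-lutidine, CH2Cl2, 0 °C to rt
Reagents that add atoms: triisopropylsilyl trifluoromethanesulfonate, CC(C)[Si](OS(=O)(=O)C(F)(F)F)(C(C)C)C(C)C
Why: O-silylation of both phenols (the chelated 2-OH calls for the triflate); TIPS ethers should withstand the DBU, aqueous phosphate, heat and titanium reagent that follow and leave with fluoride at the end.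

**Step 2**
Reactants: 3 2,4,6-trihydroxybenzoic acid; 2 2,4-bis(triisopropylsilyloxy)benzaldehyde
Product: 6 rac-2-[2,4-bis(triisopropylsilyloxy)phenyl]-5,7-dihydroxy-4H-1,3-benzodioxin-4-one, via persilylated acid 4 (not isolated), via bis-TMS benzodioxinone 5 (not isolated)
Conditions: (i) HMDS, THF, 50 °C, then evaporate; (ii) 2, TMSOTf (10 mol%), CH2Cl2, −78 to −20 °C, pyridine quench; (iii) aq. citric acid, THF, rt
Reagents that add atoms: none
Why: Noyori/Seebach-type silyl acetalisation, in which the TMS ester and one ortho TMS ether of 4 condense with the TMSOTf-activated aldehyde to the six-membered acylal with loss of hexamethyldisiloxane; the low temperature should keep O,O-acetal formation ahead of C-alkylation of the phloroglucinol ring, early silylation of the carboxyl group should suppress decarboxylation, and the two remaining aryl TMS ethers are hydrolysed on work-up.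

**Step 3**
Reactants: 6 rac-2-[2,4-bis(triisopropylsilyloxy)phenyl]-5,7-dihydroxy-4H-1,3-benzodioxin-4-one; 7 3-chloro-3-methylbut-1-yne
Product: 8 rac-2-[2,4-bis(triisopropylsilyloxy)phenyl]-5-hydroxy-7-[(2-methylbut-3-yn-2-yl)oxy]-4H-1,3-benzodioxin-4-one
Conditions: DBU, CuCl2·2H2O (1 mol%), MeCN, 0 °C
Reagents that add atoms: none
Why: Copper-catalysed propargylic etherification of a phenol (Godfrey conditions); only the unchelated, more acidic 7-OH should react, the 5-OH being held in a hydrogen bond to the lactone carbonyl.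

**Step 4**
Reactants: 8 rac-2-[2,4-bis(triisopropylsilyloxy)phenyl]-5-hydroxy-7-[(2-methylbut-3-yn-2-yl)oxy]-4H-1,3-benzodioxin-4-one
Product: 9 rac-2-[2,4-bis(triisopropylsilyloxy)phenyl]-5-hydroxy-7-[(2-methylbut-3-en-2-yl)oxy]-4H-1,3-benzodioxin-4-one
Conditions: H2 (1 atm), Lindlar catalyst, quinoline, EtOAc, rt
Reagents that add atoms: none
Why: Lindlar semi-hydrogenation stops at the alkene and gives the 1,1-dimethylallyl ether; it is placed before the iodination so that no aryl iodide is exposed to Pd/H2.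

**Step 5**
Reactants: 9 rac-2-[2,4-bis(triisopropylsilyloxy)phenyl]-5-hydroxy-7-[(2-methylbut-3-en-2-yl)oxy]-4H-1,3-benzodioxin-4-one
Product: 10 rac-2-[2,4-bis(triisopropylsilyloxy)phenyl]-5-hydroxy-6-iodo-7-[(2-methylbut-3-en-2-yl)oxy]-4H-1,3-benzodioxin-4-one
Conditions: NIS, DMF, 0 °C to rt, dark
Reagents that add atoms: N-iodosuccinimide, O=C1CCC(=O)N1I
Why: Electrophilic aromatic iodination, which in 5-hydroxy-7-alkoxy aryl carbonyl systems under neutral conditions goes ortho to the free chelated OH (C6); the silylated ring B and the monosubstituted vinyl group are far less reactive.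

**Step 6**
Reactants: 10 rac-2-[2,4-bis(triisopropylsilyloxy)phenyl]-5-hydroxy-6-iodo-7-[(2-methylbut-3-en-2-yl)oxy]-4H-1,3-benzodioxin-4-one
Product: 11 rac-2-[2,4-bis(triisopropylsilyloxy)phenyl]-5,7-dihydroxy-6-iodo-8-(3-methylbut-2-en-1-yl)-4H-1,3-benzodioxin-4-one
Conditions: toluene, 110 °C, sealed tube, dark
Reagents that add atoms: none
Why: Aromatic Claisen rearrangement ([3,3] shift) of the 1,1-dimethylallyl ether places a prenyl group on C8, the only free ortho carbon, while iodine occupies C6; tautomerisation then restores the 7-OH.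

**Step 7**
Reactants: 12 3-methylbut-1-yne
Product: 13 (E)-2-(3-methylbut-1-en-1-yl)-4,4,5,5-tetramethyl-1,3,2-dioxaborolane
Conditions: HBpin, Cp2Zr(H)Cl (5 mol%), Et3N (10 mol%), neat, rt to 40 °C, sealed
Reagents that add atoms: pinacolborane, [H]B1OC(C)(C)C(C)(C)O1
Why: Zirconocene-catalysed hydroboration of a terminal alkyne; syn, anti-Markovnikov addition fixes the E geometry.

**Step 8**
Reactants: 11 rac-2-[2,4-bis(triisopropylsilyloxy)phenyl]-5,7-dihydroxy-6-iodo-8-(3-methylbut-2-en-1-yl)-4H-1,3-benzodioxin-4-one; 13 (E)-2-(3-methylbut-1-en-1-yl)-4,4,5,5-tetramethyl-1,3,2-dioxaborolane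
Product: 14 rac-2-[2,4-bis(triisopropylsilyloxy)phenyl]-5,7-dihydroxy-6-[(E)-3-methylbut-1-en-1-yl]-8-(3-methylbut-2-en-1-yl)-4H-1,3-benzodioxin-4-one
Conditions: Pd(OAc)2 (5 mol%), SPhos (10 mol%), K3PO4, THF–H2O (10:1), 50 °C
Reagents that add atoms: none
Why: Suzuki–Miyaura coupling with retention of alkene geometry; it is run only after the Claisen shift, so that no O-propargyl or O-allyl group sits ortho to the aryl–palladium bond (which would invite 5-exo carbopalladation or π-allyl ionisation), and a bulky biaryl phosphine is chosen for the electron-rich, doubly ortho-substituted iodide.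

**Step 9**
Reactants: 14 rac-2-[2,4-bis(triisopropylsilyloxy)phenyl]-5,7-dihydroxy-6-[(E)-3-methylbut-1-en-1-yl]-8-(3-methylbut-2-en-1-yl)-4H-1,3-benzodioxin-4-one
Product: 15 rac-2-[2,4-bis(triisopropylsilyloxy)phenyl]-5,7-bis(tert-butyldimethylsilyloxy)-6-[(E)-3-methylbut-1-en-1-yl]-8-(3-methylbut-2-en-1-yl)-4H-1,3-benzodioxin-4-one
Conditions: KHMDS, THF, −78 °C; TBSCl, −78 to 0 °C
Reagents that add atoms: tert-butyldimethylsilyl chloride, CC(C)(C)[Si](C)(C)Cl
Why: O-silylation of the two hindered phenoxides under conditions free of Lewis acid, so that the acylal is not ionised; both OH groups must be masked before the titanium reagent is used.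

**Step 10**
Reactants: 15 rac-2-[2,4-bis(triisopropylsilyloxy)phenyl]-5,7-bis(tert-butyldimethylsilyloxy)-6-[(E)-3-methylbut-1-en-1-yl]-8-(3-methylbut-2-en-1-yl)-4H-1,3-benzodioxin-4-one
Product: 16 rac-2-[2,4-bis(triisopropylsilyloxy)phenyl]-5,7-bis(tert-butyldimethylsilyloxy)-6-[(E)-3-methylbut-1-en-1-yl]-8-(3-methylbut-2-en-1-yl)-4-methylidene-4H-1,3-benzodioxine
Conditions: Cp2TiMe2 (3 equiv), toluene–THF, 70 °C, dark; filtration through basic alumina (1% Et3N)
Reagents that add atoms: dimethyltitanocene, [CH3-].[CH3-].[Ti+4].c1cc[cH-]c1.c1cc[cH-]c1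
Why: Petasis methylenation of the lactone carbonyl through Cp2Ti=CH2 ([2+2]/retro-[2+2]), the usual entry to Petasis–Ferrier substrates from 1,3-dioxan-4-ones; the aluminium-free reagent avoids a premature racemic rearrangement, and the silyl ethers and the tri- and 1,2-disubstituted alkenes should be inert to it, although the peri 5-silyloxy group may slow the reaction.

**Step 11**
Reactants: 16 rac-2-[2,4-bis(triisopropylsilyloxy)phenyl]-5,7-bis(tert-butyldimethylsilyloxy)-6-[(E)-3-methylbut-1-en-1-yl]-8-(3-methylbut-2-en-1-yl)-4-methylidene-4H-1,3-benzodioxine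
Product: 17 (2S)-2-[2,4-bis(triisopropylsilyloxy)phenyl]-5,7-bis(tert-butyldimethylsilyloxy)-6-[(E)-3-methylbut-1-en-1-yl]-8-(3-methylbut-2-en-1-yl)-2,3-dihydro-4H-chromen-4-one
Conditions: 3,3'-bis(2,4,6-triisopropylphenyl)-BINOL N-triflylphosphoramide (10 mol%) of the appropriate handedness for (2S), 5 Å MS, toluene, −40 °C; Et3N quench
Reagents that add atoms: none
Why: Proposed new method: the chiral acid protonates the enol-ether oxygen O3 (C-protonation of the exocyclic CH2 followed by C2–O3 cleavage leads to the same ion pair), C2–O3 ionises, and the O1-aryl oxocarbenium ion at C2, stabilised by the 2,4-bis(silyloxy)phenyl ring, stays tethered through O1 to the enol of the aryl methyl ketone, whose terminal carbon adds to C2 to form C2–C3 and, after loss of the enol proton to the catalyst anion, the C4 ketone. The closest known reactions are the Lewis-acid Petasis–Ferrier rearrangement of 4-methylene-1,3-dioxanes to tetrahydropyran-4-ones and the chiral-phosphoric-acid aza-Petasis–Ferrier rearrangement of hemiaminal vinyl ethers; a chiral Brønsted acid version on an O,O-acetal of a benzo-fused dioxine has not been described. Ring C closes in a 6-(enolendo)-endo-trig mode. C2 is set by the chiral phosphoramide anion, which should hold the enol O–H by a hydrogen bond while paired with the planar cation and so shield one face of C2; because ionisation erases the acetal centre, both enantiomers of 16 converge on the same ion pair. The step needs enantioface selectivity and chemoselectivity for the tethered enol over the C8 prenyl and C6 alkenyl π-bonds and over water: the six-membered intramolecular reach and much higher nucleophilicity of the enol, the sieves, and the low temperature (which should also disfavour re-ionisation of the benzylic C2–O1 bond of 17) are relied on for this.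

**Step 12**
Reactants: 17 (2S)-2-[2,4-bis(triisopropylsilyloxy)phenyl]-5,7-bis(tert-butyldimethylsilyloxy)-6-[(E)-3-methylbut-1-en-1-yl]-8-(3-methylbut-2-en-1-yl)-2,3-dihydro-4H-chromen-4-one
Product: 18 (2S)-2-(2,4-dihydroxyphenyl)-5,7-dihydroxy-6-[(E)-3-methylbut-1-en-1-yl]-8-(3-methylbut-2-en-1-yl)-2,3-dihydro-4H-chromen-4-one
Conditions: TBAF, AcOH (1:1.2), THF, 0 °C
Reagents that add atoms: none
Why: Fluoride cleavage of the four aryl silyl ethers; the acetic acid buffer should keep phenoxides, which open flavanones by retro-oxa-Michael reaction and would racemise C2, from building up, and it leaves the prenyl and alkenyl groups untouched.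

**Compound list**

1 | 2,4-dihydroxybenzaldehyde | O=Cc1ccc(O)cc1O | starting material
2 | 2,4-bis(triisopropylsilyloxy)benzaldehyde | O=Cc1ccc(O[Si](C(C)C)(C(C)C)C(C)C)cc1O[Si](C(C)C)(C(C)C)C(C)C | intermediate
3 | 2,4,6-trihydroxybenzoic acid | O=C(O)c1c(O)cc(O)cc1O | starting material
4 | trimethylsilyl 2,4,6-tris(trimethylsilyloxy)benzoate (not isolated) | C[Si](C)(C)OC(=O)c1c(O[Si](C)(C)C)cc(O[Si](C)(C)C)cc1O[Si](C)(C)C | intermediate
5 | rac-2-[2,4-bis(triisopropylsilyloxy)phenyl]-5,7-bis(trimethylsilyloxy)-4H-1,3-benzodioxin-4-one (not isolated) | O=C1OC(c2ccc(O[Si](C(C)C)(C(C)C)C(C)C)cc2O[Si](C(C)C)(C(C)C)C(C)C)Oc2cc(O[Si](C)(C)C)cc(O[Si](C)(C)C)c21 | intermediate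
6 | rac-2-[2,4-bis(triisopropylsilyloxy)phenyl]-5,7-dihydroxy-4H-1,3-benzodioxin-4-one | O=C1OC(c2ccc(O[Si](C(C)C)(C(C)C)C(C)C)cc2O[Si](C(C)C)(C(C)C)C(C)C)Oc2cc(O)cc(O)c21 | intermediate
7 | 3-chloro-3-methylbut-1-yne | CC(C)(Cl)C#C | starting material
8 | rac-2-[2,4-bis(triisopropylsilyloxy)phenyl]-5-hydroxy-7-[(2-methylbut-3-yn-2-yl)oxy]-4H-1,3-benzodioxin-4-one | O=C1OC(c2ccc(O[Si](C(C)C)(C(C)C)C(C)C)cc2O[Si](C(C)C)(C(C)C)C(C)C)Oc2cc(OC(C)(C)C#C)cc(O)c21 | intermediate
9 | rac-2-[2,4-bis(triisopropylsilyloxy)phenyl]-5-hydroxy-7-[(2-methylbut-3-en-2-yl)oxy]-4H-1,3-benzodioxin-4-one | O=C1OC(c2ccc(O[Si](C(C)C)(C(C)C)C(C)C)cc2O[Si](C(C)C)(C(C)C)C(C)C)Oc2cc(OC(C)(C)C=C)cc(O)c21 | intermediate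
10 | rac-2-[2,4-bis(triisopropylsilyloxy)phenyl]-5-hydroxy-6-iodo-7-[(2-methylbut-3-en-2-yl)oxy]-4H-1,3-benzodioxin-4-one | O=C1OC(c2ccc(O[Si](C(C)C)(C(C)C)C(C)C)cc2O[Si](C(C)C)(C(C)C)C(C)C)Oc2cc(OC(C)(C)C=C)c(I)c(O)c21 | intermediate
11 | rac-2-[2,4-bis(triisopropylsilyloxy)phenyl]-5,7-dihydroxy-6-iodo-8-(3-methylbut-2-en-1-yl)-4H-1,3-benzodioxin-4-one | O=C1OC(c2ccc(O[Si](C(C)C)(C(C)C)C(C)C)cc2O[Si](C(C)C)(C(C)C)C(C)C)Oc2c(CC=C(C)C)c(O)c(I)c(O)c21 | intermediate
12 | 3-methylbut-1-yne | CC(C)C#C | starting material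
13 | (E)-2-(3-methylbut-1-en-1-yl)-4,4,5,5-tetramethyl-1,3,2-dioxaborolane | CC(C)/C=C/B1OC(C)(C)C(C)(C)O1 | intermediate
14 | rac-2-[2,4-bis(triisopropylsilyloxy)phenyl]-5,7-dihydroxy-6-[(E)-3-methylbut-1-en-1-yl]-8-(3-methylbut-2-en-1-yl)-4H-1,3-benzodioxin-4-one | O=C1OC(c2ccc(O[Si](C(C)C)(C(C)C)C(C)C)cc2O[Si](C(C)C)(C(C)C)C(C)C)Oc2c(CC=C(C)C)c(O)c(/C=C/C(C)C)c(O)c21 | intermediate
15 | rac-2-[2,4-bis(triisopropylsilyloxy)phenyl]-5,7-bis(tert-butyldimethylsilyloxy)-6-[(E)-3-methylbut-1-en-1-yl]-8-(3-methylbut-2-en-1-yl)-4H-1,3-benzodioxin-4-one | O=C1OC(c2ccc(O[Si](C(C)C)(C(C)C)C(C)C)cc2O[Si](C(C)C)(C(C)C)C(C)C)Oc2c(CC=C(C)C)c(O[Si](C)(C)C(C)(C)C)c(/C=C/C(C)C)c(O[Si](C)(C)C(C)(C)C)c21 | intermediate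
16 | rac-2-[2,4-bis(triisopropylsilyloxy)phenyl]-5,7-bis(tert-butyldimethylsilyloxy)-6-[(E)-3-methylbut-1-en-1-yl]-8-(3-methylbut-2-en-1-yl)-4-methylidene-4H-1,3-benzodioxine | C=C1OC(c2ccc(O[Si](C(C)C)(C(C)C)C(C)C)cc2O[Si](C(C)C)(C(C)C)C(C)C)Oc2c(CC=C(C)C)c(O[Si](C)(C)C(C)(C)C)c(/C=C/C(C)C)c(O[Si](C)(C)C(C)(C)C)c21 | intermediate
17 | (2S)-2-[2,4-bis(triisopropylsilyloxy)phenyl]-5,7-bis(tert-butyldimethylsilyloxy)-6-[(E)-3-methylbut-1-en-1-yl]-8-(3-methylbut-2-en-1-yl)-2,3-dihydro-4H-chromen-4-one | CC(C)=CCc1c(O[Si](C)(C)C(C)(C)C)c(/C=C/C(C)C)c(O[Si](C)(C)C(C)(C)C)c2c1O[C@H](c1ccc(O[Si](C(C)C)(C(C)C)C(C)C)cc1O[Si](C(C)C)(C(C)C)C(C)C)CC2=O | intermediate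
18 | (2S)-2-(2,4-dihydroxyphenyl)-5,7-dihydroxy-6-[(E)-3-methylbut-1-en-1-yl]-8-(3-methylbut-2-en-1-yl)-2,3-dihydro-4H-chromen-4-one (CNP0290067.1) | CC(C)=CCc1c(O)c(/C=C/C(C)C)c(O)c2c1O[C@H](c1ccc(O)cc1O)CC2=O | target

**Step count and risks**

Total step count: 12. Longest linear sequence: 11 steps (1 → 2 → 6 → 8 → 9 → 10 → 11 → 14 → 15 → 16 → 17 → 18; step 7 is the side branch).

Steps most likely to fail:

1. Step 11 (Proposed new method). What may go wrong: too little enantioface discrimination inside the ion pair, a racemic background rearrangement, hydrolysis of the ion pair by traces of water, or erosion of the product by re-ionisation at C2. Fallback by known chemistry, setting out from 16 and returning at 17: 16 is hydrolysed (wet silica gel or dilute oxalic acid, THF–H2O) to the o-hydroxyacetophenone F1 with release of aldehyde 2. The dilithium enolate of F1 (LiHMDS, THF, −78 °C) is added to 2 to give the racemic aldol F2. An intramolecular Mitsunobu etherification (PPh3, DIAD, THF, 0 °C) closes ring C to the racemic flavanone F3. Preparative HPLC on a chiral stationary phase then provides 17.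

2. Step 8. What may go wrong: slow oxidative addition into the electron-rich C–I bond flanked by two phenoxides, with competing protodeiodination, and attack of the aqueous base on the acylal. Fallback, setting out from 11 and 12 and returning at 14: 12 is hydrostannylated (Bu3SnH, PdCl2(PPh3)2, THF), which for an α-branched alkyne should give mainly the (E)-alkenylstannane F4. F4 is then coupled with 11 in a base-free Stille reaction (Pd2(dba)3, AsPh3, DMF, 50 °C) to give 14.

3. Step 6. What may go wrong: a [3,3] shift onto the iodine-bearing C6 followed by loss of iodine from the dienone, which drains material into an iodine-free 6-prenyl phenol. Fallback, setting out from 6 and returning at 14, in which the alkenyl group takes over the blocking of C6: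
   - Diol 6 is silylated at the unchelated 7-OH (TBSCl, imidazole, DMF, 0 °C) to the 7-O-TBS ether F5.
   - F5 is iodinated ortho to the 5-OH (NIS, DMF) to the 6-iodide F6.
   - F6 is coupled with 13 under the conditions of step 8; the aqueous base should also remove the labile 7-O-silyl group, giving the 6-alkenyl diol F7.
   - F7 is alkylated at O7 with 7 (DBU, CuCl2, MeCN) to the propargyl ether F8.
   - Lindlar reduction of F8 gives the dimethylallyl ether F9.
   - Heating F9 in toluene at 110 °C moves the prenyl group to C8 and gives 14.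

**Further compounds**

F1 | step 11 | 1-[4,6-bis(tert-butyldimethylsilyloxy)-2-hydroxy-5-[(E)-3-methylbut-1-en-1-yl]-3-(3-methylbut-2-en-1-yl)phenyl]ethan-1-one | CC(=O)c1c(O)c(CC=C(C)C)c(O[Si](C)(C)C(C)(C)C)c(/C=C/C(C)C)c1O[Si](C)(C)C(C)(C)C
F2 | step 11 | rac-3-[2,4-bis(triisopropylsilyloxy)phenyl]-1-[4,6-bis(tert-butyldimethylsilyloxy)-2-hydroxy-5-[(E)-3-methylbut-1-en-1-yl]-3-(3-methylbut-2-en-1-yl)phenyl]-3-hydroxypropan-1-one | OC(CC(=O)c1c(O)c(CC=C(C)C)c(O[Si](C)(C)C(C)(C)C)c(/C=C/C(C)C)c1O[Si](C)(C)C(C)(C)C)c1ccc(O[Si](C(C)C)(C(C)C)C(C)C)cc1O[Si](C(C)C)(C(C)C)C(C)C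
F3 | step 11 | racemic form of 17 | CC(C)=CCc1c(O[Si](C)(C)C(C)(C)C)c(/C=C/C(C)C)c(O[Si](C)(C)C(C)(C)C)c2c1OC(c1ccc(O[Si](C(C)C)(C(C)C)C(C)C)cc1O[Si](C(C)C)(C(C)C)C(C)C)CC2=O
F4 | step 8 | (E)-tributyl(3-methylbut-1-en-1-yl)stannane | CCCC[Sn](CCCC)(CCCC)/C=C/C(C)C
F5 | step 6 | rac-2-[2,4-bis(triisopropylsilyloxy)phenyl]-7-(tert-butyldimethylsilyloxy)-5-hydroxy-4H-1,3-benzodioxin-4-one | O=C1OC(c2ccc(O[Si](C(C)C)(C(C)C)C(C)C)cc2O[Si](C(C)C)(C(C)C)C(C)C)Oc2cc(O[Si](C)(C)C(C)(C)C)cc(O)c21
F6 | step 6 | rac-2-[2,4-bis(triisopropylsilyloxy)phenyl]-7-(tert-butyldimethylsilyloxy)-5-hydroxy-6-iodo-4H-1,3-benzodioxin-4-one | O=C1OC(c2ccc(O[Si](C(C)C)(C(C)C)C(C)C)cc2O[Si](C(C)C)(C(C)C)C(C)C)Oc2cc(O[Si](C)(C)C(C)(C)C)c(I)c(O)c21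
F7 | step 6 | rac-2-[2,4-bis(triisopropylsilyloxy)phenyl]-5,7-dihydroxy-6-[(E)-3-methylbut-1-en-1-yl]-4H-1,3-benzodioxin-4-one | O=C1OC(c2ccc(O[Si](C(C)C)(C(C)C)C(C)C)cc2O[Si](C(C)C)(C(C)C)C(C)C)Oc2cc(O)c(/C=C/C(C)C)c(O)c21
F8 | step 6 | rac-2-[2,4-bis(triisopropylsilyloxy)phenyl]-5-hydroxy-6-[(E)-3-methylbut-1-en-1-yl]-7-[(2-methylbut-3-yn-2-yl)oxy]-4H-1,3-benzodioxin-4-one | O=C1OC(c2ccc(O[Si](C(C)C)(C(C)C)C(C)C)cc2O[Si](C(C)C)(C(C)C)C(C)C)Oc2cc(OC(C)(C)C#C)c(/C=C/C(C)C)c(O)c21
F9 | step 6 | rac-2-[2,4-bis(triisopropylsilyloxy)phenyl]-5-hydroxy-6-[(E)-3-methylbut-1-en-1-yl]-7-[(2-methylbut-3-en-2-yl)oxy]-4H-1,3-benzodioxin-4-one | O=C1OC(c2ccc(O[Si](C(C)C)(C(C)C)C(C)C)cc2O[Si](C(C)C)(C(C)C)C(C)C)Oc2cc(OC(C)(C)C=C)c(/C=C/C(C)C)c(O)c21
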